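**Assumption:** labdane numbering (C1–C20) is used; the SMILES is read as 19-angeloyloxy-labda-7,13(Z)-dien-15-oic acid, 4S,5R,9S,10R (4β-CH2O axial, 5α-H, 9β side chain, 10β-Me); (−)-8-phenylmenthol is a recoverable chiral auxiliary and is listed with the reagents.

## Retrosynthetic overview

1. 18 ⇒ hydroxy acid 15 + angelic acid 16 (ester bond last); 15 ⇒ bicyclic keto diester 11 (delete C3=O, hydrolyse the C15 ester, reduce the C19 auxiliary ester).
2. 11 ⇒ acyclic trienyl α-methyl β-keto ester 10. One Mn(III) radical cascade forms C4–C5 (ring A first), then C10–C9 (ring B), and ends by loss of MeSO2• from C7, which places the Δ7 alkene. The 8-phenylmenthyl ester fixes the absolute sense.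
3. 10 ⇒ acetoacetate dianion (C1–C2 bond, then C-methylation) + allylic bromide 7; 7 ⇒ sulfone carbanion of 6 (C6–C7 bond) + dibromide 2.
4. 6 ⇒ methyl acetoacetate dianion + 2 (C11–C12 bond), MeSO2Na at C7, then (E)-enol triflate / Me2CuLi for the 13Z enoate.

## Route

Step 1
Reactants: 1 methyl acetoacetate; 2 (E)-1,4-dibromo-2-methylbut-2-ene
Product: 3 methyl (6E)-8-bromo-7-methyl-3-oxooct-6-enoate
Conditions: 1, NaH, THF, 0 °C; n-BuLi, 0 °C; cannulate into 2 (3 equiv), THF, −78 → −20 °C; 1 M HCl at −20 °C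
Reagents that add atoms: none
Why: Weiler dianion γ-alkylation; the terminal carbanion displaces the more reactive γ,γ-disubstituted (prenyl-type) bromide of 2 by SN2, excess 2 and a cold quench suppress bis-alkylation and enolate ring closure, and the E alkene of 2 is carried over unchanged.

Step 2
Reactants: 3 methyl (6E)-8-bromo-7-methyl-3-oxooct-6-enoate
Product: 4 methyl (6E)-7-methyl-8-(methylsulfonyl)-3-oxooct-6-enoate
Conditions: MeSO2Na (1.5 equiv), DMF, rt
Reagents that add atoms: sodium methanesulfinate, CS(=O)[O-].[Na+]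
Why: SN2 S-alkylation of the sulfinate by the primary allylic bromide gives the allyl sulfone that later serves as both carbanion handle and radical leaving group; no stereocentre is formed.

Step 3
Reactants: 4 methyl (6E)-7-methyl-8-(methylsulfonyl)-3-oxooct-6-enoate
Product: 5 methyl (2E,6E)-7-methyl-8-(methylsulfonyl)-3-(trifluoromethylsulfonyloxy)octa-2,6-dienoate
Conditions: Tf2O (1.5 equiv), aq. Me4NOH, toluene, 0–5 °C
Reagents that add atoms: triflic anhydride, O=S(=O)(OS(=O)(=O)C(F)(F)F)C(F)(F)F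
Why: Stereoselective enol triflation of a β-keto ester; the non-chelated tetramethylammonium enolate reacts in its open form and gives the (E)-enol triflate (TfO trans to CO2Me).

Step 4
Reactants: 5 methyl (2E,6E)-7-methyl-8-(methylsulfonyl)-3-(trifluoromethylsulfonyloxy)octa-2,6-dienoate
Product: 6 methyl (2Z,6E)-3,7-dimethyl-8-(methylsulfonyl)octa-2,6-dienoate
Conditions: Me2CuLi (from MeLi, CuI; 2 equiv), THF, −78 → −40 °C; aq. NH4Cl
Reagents that add atoms: lithium dimethylcuprate (made from methyllithium, [Li]C, and CuI), [Li+].C[Cu-]C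
Why: Gilman cuprate addition–elimination on the β-triflyloxy enoate goes with retention, so the new methyl is trans to CO2Me and the chain cis, which sets the 13Z enoate geometry.

Step 5
Reactants: 6 methyl (2Z,6E)-3,7-dimethyl-8-(methylsulfonyl)octa-2,6-dienoate; 2 (E)-1,4-dibromo-2-methylbut-2-ene
Product: 7 methyl (2Z,6E,10E)-12-bromo-3,7,11-trimethyl-8-(methylsulfonyl)dodeca-2,6,10-trienoate
Conditions: LDA (1.05 equiv), THF, −78 °C; cannulate into 2 (3 equiv), THF, −78 → −40 °C
Reagents that add atoms: none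
Why: Julia-type α-alkylation of the allyl sulfone carbanion at the prenyl-type bromide of 2 (SN2); the sulfone-bearing carbon is formed racemic, which is harmless because it is erased in step 8.

Step 6
Reactants: 1 methyl acetoacetate
Product: 8 (−)-8-phenylmenthyl acetoacetate [(1R,2S,5R)-5-methyl-2-(2-phenylpropan-2-yl)cyclohexyl 3-oxobutanoate]
Conditions: (−)-8-phenylmenthol (0.5 equiv), DMAP (cat.), toluene, reflux, 4 Å MS (−MeOH)
Reagents that add atoms: (−)-8-phenylmenthol, CC(C)(c1ccccc1)[C@@H]2CC[C@@H](C)C[C@H]2O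
Why: DMAP-catalysed transesterification of an acetoacetate (via the acylketene) installs the auxiliary; its three stereocentres are untouched.

Step 7
Reactants: 8 (−)-8-phenylmenthyl acetoacetate; 7 methyl (2Z,6E,10E)-12-bromo-3,7,11-trimethyl-8-(methylsulfonyl)dodeca-2,6,10-trienoate
Product: 10 1-[(−)-8-phenylmenthyl] 16-methyl (6E,10E,14Z)-2,6,10,14-tetramethyl-9-(methylsulfonyl)-3-oxohexadeca-6,10,14-trienedioate, via unmethylated keto diester 9 (not isolated)
Conditions: 8, NaH, THF, 0 °C; n-BuLi, 0 °C; 7 (0.9 equiv), −78 → −20 °C; then MeI (3 equiv), DMPU, rt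
Reagents that add atoms: iodomethane, CI
Why: Weiler dianion γ-alkylation by the remaining allylic bromide, then C-methylation of the resulting β-keto ester enolate in the same flask; C2 and C9 of the chain are left as mixtures because both are erased in step 8.

Step 8
Reactants: 10 1-[(−)-8-phenylmenthyl] 16-methyl (6E,10E,14Z)-2,6,10,14-tetramethyl-9-(methylsulfonyl)-3-oxohexadeca-6,10,14-trienedioate
Product: 11 (−)-8-phenylmenthyl 15-methoxy-3,15-dioxolabda-7,13(Z)-dien-19-oate (4β-ester axial, 5α-H, 9β side chain, 10β-Me)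
Conditions: Mn(OAc)3·2H2O (2.5 equiv), degassed AcOH (0.03 M), 25–40 °C, no Cu(II); minor diastereomer removed by chromatography
Reagents that add atoms: none
Why: Proposed new method: Mn(III) oxidises the enol of the α-methyl β-keto ester to the electrophilic tertiary C4 radical, which closes ring A 6-endo onto C5 of the (E)-C5=C10 alkene through a chair with the two carbonyls anti, so the ester ends axial (C19) and 5-H/10-Me trans; the tertiary C10 radical then closes ring B 6-endo onto C9 of the (E)-allyl sulfone (chair, trans-decalin, 9β side chain), and the β-sulfonyl C8 radical expels MeSO2• to give only the Δ7 alkene, while the auxiliary's phenyl ring shields one face of the planar radical and fixes the absolute sense (natural 4β-ester series, by analogy with the Mn(III) cyclisation of 8-phenylmenthyl 2-methylacetoacetates of this type); closest known reaction types: Mn(III)-based oxidative free-radical polyene cyclisation (normally ended by Cu(II) oxidation) and radical allylation by addition–β-fragmentation of allyl sulfones.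

Step 9
Reactants: 11 (−)-8-phenylmenthyl 15-methoxy-3,15-dioxolabda-7,13(Z)-dien-19-oate
Product: 13 (−)-8-phenylmenthyl 15-methoxy-15-oxolabda-7,13(Z)-dien-19-oate, via tosylhydrazone 12 (not isolated)
Conditions: TsNHNH2, EtOH, 70 °C; evaporate; catecholborane, CHCl3, 0 °C → rt; NaOAc·3H2O, 60 °C
Reagents that add atoms: none
Why: Caglioti/Kabalka tosylhydrazone reduction (hydride to C=N, then loss of sulfinate and N2) turns the C3 ketone into CH2 without touching the esters, the alkenes or any stereocentre.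

Step 10
Reactants: 13 (−)-8-phenylmenthyl 15-methoxy-15-oxolabda-7,13(Z)-dien-19-oate
Product: 14 19-[(−)-8-phenylmenthyloxy]-19-oxolabda-7,13(Z)-dien-15-oic acid
Conditions: LiOH·H2O, THF/MeOH/H2O, rt; HCl to pH 3
Reagents that add atoms: lithium hydroxide, [Li+].[OH-]
Why: Saponification is selective for the unhindered C15 methyl ester because the axial neopentyl 8-phenylmenthyl ester at C4 is inert to hydroxide.

Step 11
Reactants: 14 19-[(−)-8-phenylmenthyloxy]-19-oxolabda-7,13(Z)-dien-15-oic acid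
Product: 15 19-hydroxylabda-7,13(Z)-dien-15-oic acid
Conditions: LiEt3BH (6 equiv), THF, 0 → 60 °C; aq. HCl
Reagents that add atoms: none
Why: Super-Hydride ester reduction; the first equivalent makes the C15 carboxylate, which resists hydride, while the hindered ester is reduced to the C19 primary alcohol and the auxiliary is released.

Step 12
Reactants: 15 19-hydroxylabda-7,13(Z)-dien-15-oic acid; 16 angelic acid
Product: 18 19-(angeloyloxy)labda-7,13(Z)-dien-15-oic acid (target), via mixed anhydride 17 (not isolated)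
Conditions: 16, 2,4,6-Cl3C6H2COCl, Et3N, toluene, rt (gives 17, filtered); 15, LiHMDS (2.1 equiv), THF, −78 °C, then 17 (1.5 equiv), −78 → 0 °C; aq. NaHCO3, then HCl to pH 3
Reagents that add atoms: none
Why: Acylation of the lithium alkoxide by a Yamaguchi-type mixed anhydride at the less hindered angeloyl carbonyl; the cold, amine-free acyl transfer keeps the angelate Z geometry, and any mixed anhydride formed at the C15 carboxylate is hydrolysed on work-up.

## Compound list

1 | methyl acetoacetate (methyl 3-oxobutanoate) | CC(=O)CC(=O)OC | starting material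
2 | (E)-1,4-dibromo-2-methylbut-2-ene | BrC/C(C)=C/CBr | starting material
3 | methyl (6E)-8-bromo-7-methyl-3-oxooct-6-enoate | COC(=O)CC(=O)CC/C=C(\C)CBr | intermediate
4 | methyl (6E)-7-methyl-8-(methylsulfonyl)-3-oxooct-6-enoate | COC(=O)CC(=O)CC/C=C(\C)CS(C)(=O)=O | intermediate
5 | methyl (2E,6E)-7-methyl-8-(methylsulfonyl)-3-(trifluoromethylsulfonyloxy)octa-2,6-dienoate | COC(=O)/C=C(/OS(=O)(=O)C(F)(F)F)CC/C=C(\C)CS(C)(=O)=O | intermediate
6 | methyl (2Z,6E)-3,7-dimethyl-8-(methylsulfonyl)octa-2,6-dienoate | COC(=O)/C=C(/C)CC/C=C(\C)CS(C)(=O)=O | intermediate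
7 | methyl (2Z,6E,10E)-12-bromo-3,7,11-trimethyl-8-(methylsulfonyl)dodeca-2,6,10-trienoate (C8 racemic) | COC(=O)/C=C(/C)CC/C=C(\C)C(C/C=C(\C)CBr)S(C)(=O)=O | intermediate
8 | (−)-8-phenylmenthyl acetoacetate | CC(C)(c1ccccc1)[C@@H]2CC[C@@H](C)C[C@H]2OC(=O)CC(C)=O | intermediate
9 | 1-[(−)-8-phenylmenthyl] 16-methyl (6E,10E,14Z)-6,10,14-trimethyl-9-(methylsulfonyl)-3-oxohexadeca-6,10,14-trienedioate (present as its enolate) | CC(C)(c1ccccc1)[C@@H]2CC[C@@H](C)C[C@H]2OC(=O)CC(=O)CC/C(C)=C/CC(S(C)(=O)=O)/C(C)=C/CC/C(C)=C\C(=O)OC | intermediate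
10 | 1-[(−)-8-phenylmenthyl] 16-methyl (6E,10E,14Z)-2,6,10,14-tetramethyl-9-(methylsulfonyl)-3-oxohexadeca-6,10,14-trienedioate (mixture at C2 and C9) | CC(C)(c1ccccc1)[C@@H]2CC[C@@H](C)C[C@H]2OC(=O)C(C)C(=O)CC/C(C)=C/CC(S(C)(=O)=O)/C(C)=C/CC/C(C)=C\C(=O)OC | intermediate
11 | (−)-8-phenylmenthyl 15-methoxy-3,15-dioxolabda-7,13(Z)-dien-19-oate | CC(C)(c1ccccc1)[C@@H]2CC[C@@H](C)C[C@H]2OC(=O)[C@@]3(C)C(=O)CC[C@]4(C)[C@@H](CC/C(C)=C\C(=O)OC)C(C)=CC[C@@H]34 | intermediate
12 | 3-tosylhydrazone of 11 | CC(C)(c1ccccc1)[C@@H]2CC[C@@H](C)C[C@H]2OC(=O)[C@@]3(C)C(=NNS(=O)(=O)c5ccc(C)cc5)CC[C@]4(C)[C@@H](CC/C(C)=C\C(=O)OC)C(C)=CC[C@@H]34 | intermediate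
13 | (−)-8-phenylmenthyl 15-methoxy-15-oxolabda-7,13(Z)-dien-19-oate | CC(C)(c1ccccc1)[C@@H]2CC[C@@H](C)C[C@H]2OC(=O)[C@@]3(C)CCC[C@]4(C)[C@@H](CC/C(C)=C\C(=O)OC)C(C)=CC[C@@H]34 | intermediate
14 | 19-[(−)-8-phenylmenthyloxy]-19-oxolabda-7,13(Z)-dien-15-oic acid | CC(C)(c1ccccc1)[C@@H]2CC[C@@H](C)C[C@H]2OC(=O)[C@@]3(C)CCC[C@]4(C)[C@@H](CC/C(C)=C\C(=O)O)C(C)=CC[C@@H]34 | intermediate
15 | 19-hydroxylabda-7,13(Z)-dien-15-oic acid | OC[C@@]1(C)CCC[C@]2(C)[C@@H](CC/C(C)=C\C(=O)O)C(C)=CC[C@@H]12 | intermediate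
16 | angelic acid ((Z)-2-methylbut-2-enoic acid) | C/C=C(/C)C(=O)O | starting material
17 | angelic 2,4,6-trichlorobenzoic anhydride | C/C=C(/C)C(=O)OC(=O)c1c(Cl)cc(Cl)cc1Cl | intermediate
18 | 19-(angeloyloxy)labda-7,13(Z)-dien-15-oic acid (CNP0249147.1) | C/C=C(/C)C(=O)OC[C@@]1(C)CCC[C@]2(C)[C@@H](CC/C(C)=C\C(=O)O)C(C)=CC[C@@H]12 | target

## Step count and risks

Total steps: 12. Longest linear sequence: 11 (steps 1–5, then 7–12); step 6 is a one-step side branch.

Most likely to fail:

**Step 8 (radical cascade).** The C8 radical may fragment slowly for the C7 epimer whose C–S bond is equatorial, Mn(III) may intercept intermediate radicals, and the auxiliary's facial bias is taken by analogy. Fallback, setting out from 10 and returning at 11: deprotonate with NaH and brominate with NBS (THF, 0 °C) to give the α-bromo keto diester F1. Then run an oxidant-free atom-abstraction chain with hexabutylditin under a sun lamp (benzene, 40 °C). Bu3Sn• removes bromine, the same C4 radical cyclises twice, and the expelled MeSO2• regenerates Bu3Sn• from the ditin, so the C8 radical can only fragment.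

**Step 9 (deoxygenation).** The C3 ketone sits next to the quaternary C4 and the bulky ester, so hydrazone formation or hydride delivery may stall. Fallback, setting out from 11 and returning at 13: NaBH4 (MeOH, 0 °C) gives the 3β-hydroxy diester F2. 1,1′-Thiocarbonyldiimidazole with DMAP (DCE, reflux) gives the 3-O-(imidazol-1-ylthiocarbonyl) diester F3. Barton–McCombie reduction (Bu3SnH, AIBN, toluene, 100 °C) then gives 13.

**Step 11 (ester reduction beside the free acid).** The doubly hindered ester may need forcing conditions under which the carboxylate is no longer inert. Fallback, setting out from 13 (skipping step 10) and returning at 15: LiAlH4 (THF, reflux) reduces both esters to labda-7,13(Z)-diene-15,19-diol F4. MnO2 (CH2Cl2, rt) oxidises only the allylic alcohol to 19-hydroxylabda-7,13(Z)-dien-15-al F5. Pinnick oxidation (NaClO2, NaH2PO4, 2-methyl-2-butene, t-BuOH/H2O) gives 15.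

## Further compounds

F1 | step 8 | 1-[(−)-8-phenylmenthyl] 16-methyl (6E,10E,14Z)-2-bromo-2,6,10,14-tetramethyl-9-(methylsulfonyl)-3-oxohexadeca-6,10,14-trienedioate | CC(C)(c1ccccc1)[C@@H]2CC[C@@H](C)C[C@H]2OC(=O)C(C)(Br)C(=O)CC/C(C)=C/CC(S(C)(=O)=O)/C(C)=C/CC/C(C)=C\C(=O)OC
F2 | step 9 | (−)-8-phenylmenthyl 3β-hydroxy-15-methoxy-15-oxolabda-7,13(Z)-dien-19-oate | CC(C)(c1ccccc1)[C@@H]2CC[C@@H](C)C[C@H]2OC(=O)[C@@]3(C)[C@@H](O)CC[C@]4(C)[C@@H](CC/C(C)=C\C(=O)OC)C(C)=CC[C@@H]34
F3 | step 9 | (−)-8-phenylmenthyl 3β-(imidazol-1-ylthiocarbonyloxy)-15-methoxy-15-oxolabda-7,13(Z)-dien-19-oate | CC(C)(c1ccccc1)[C@@H]2CC[C@@H](C)C[C@H]2OC(=O)[C@@]3(C)[C@@H](OC(=S)n5ccnc5)CC[C@]4(C)[C@@H](CC/C(C)=C\C(=O)OC)C(C)=CC[C@@H]34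
F4 | step 11 | labda-7,13(Z)-diene-15,19-diol | OC[C@@]1(C)CCC[C@]2(C)[C@@H](CC/C(C)=C\CO)C(C)=CC[C@@H]12
F5 | step 11 | 19-hydroxylabda-7,13(Z)-dien-15-al | OC[C@@]1(C)CCC[C@]2(C)[C@@H](CC/C(C)=C\C=O)C(C)=CC[C@@H]12
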